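The target (pyrrhoxanthin) is cut at the C10′–C11′ single bond: the bond between the CH of the C(CH3)=CH unit on the alkyne of the acetoxycyclohexene (ring A) and the terminal CH of the triene leading to the (Z)-ylidenebutenolide (ring B) and the epoxycyclohexanol (ring C). Because this sp2–sp2 bond lies between two E-alkenes that can be made beforehand, one stereoretentive, neutral Stille coupling joins the ring-A (E)-alkenyl iodide (C14 skeleton, acetate in place) with a C23 trienylstannane already carrying rings B and C, the anti-epoxide and the free hydroxyl, and gives the unprotected target in the last step. Both six-membered rings come from one actinol-derived enol triflate.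

Key step: step 19

Assumption: (4R,6R)-actinol (the industrial zeaxanthin intermediate) is taken as a purchasable chiral-pool material, as are propiolic acid, (E)-3-methylpent-2-en-4-yn-1-ol, (E)-1,2-bis(tributylstannyl)ethene and 1,4-bis(trimethylsilyl)buta-1,3-diyne.

Step 1
Reactants: 1 (4R,6R)-4-hydroxy-2,2,6-trimethylcyclohexanone
Product: 2 (4R,6R)-4-(tert-butyldimethylsilyloxy)-2,2,6-trimethylcyclohexanone
Conditions: TBSCl, imidazole, DMF, rt
Reagents that add atoms: tert-butyldimethylsilyl chloride, CC(C)(C)[Si](C)(C)Cl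
Why: Silyl ether formation at the only hydroxyl; neither stereocentre is touched.

Step 2
Reactants: 2 (4R,6R)-4-(tert-butyldimethylsilyloxy)-2,2,6-trimethylcyclohexanone
Product: 4 (R)-4-(tert-butyldimethylsilyloxy)-2,6,6-trimethylcyclohex-1-en-1-yl trifluoromethanesulfonate, via lithium enolate 3 (not isolated)
Conditions: LiN(iPr)2, THF, −78 → 0 °C; PhNTf2, 0 °C → rt
Reagents that add atoms: N-phenylbis(trifluoromethanesulfonimide), O=S(=O)(N(c1ccccc1)S(=O)(=O)C(F)(F)F)C(F)(F)F
Why: Enolate O-triflation; the ketone has a single enolisable α-CH, so only the tetrasubstituted enol triflate can form, and the methyl-bearing stereocentre is removed on purpose.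

Step 3
Reactants: 4 (R)-4-(tert-butyldimethylsilyloxy)-2,6,6-trimethylcyclohex-1-en-1-yl trifluoromethanesulfonate
Product: 5 methyl (R)-4-(tert-butyldimethylsilyloxy)-2,6,6-trimethylcyclohex-1-ene-1-carboxylate
Conditions: Pd(OAc)2 (5 mol %), PPh3 (10 mol %), CO (1 atm), Et3N, MeOH/DMF, 60 °C
Reagents that add atoms: carbon monoxide, [C-]#[O+]; methanol, CO
Why: Palladium-catalysed alkoxycarbonylation of an enol triflate (oxidative addition, CO insertion, methanolysis), well established for 2,6,6-trimethylcyclohexenyl triflates.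

Step 4
Reactants: 5 methyl (R)-4-(tert-butyldimethylsilyloxy)-2,6,6-trimethylcyclohex-1-ene-1-carboxylate
Product: 6 [(R)-4-(tert-butyldimethylsilyloxy)-2,6,6-trimethylcyclohex-1-en-1-yl]methanol
Conditions: i-Bu2AlH (2.5 equiv), CH2Cl2, −78 → 0 °C; Rochelle salt work-up
Reagents that add atoms: none
Why: 1,2-Reduction of the hindered conjugated ester to the primary allylic alcohol with an aluminium hydride; the silyl ether is inert.

Step 5
Reactants: 6 [(R)-4-(tert-butyldimethylsilyloxy)-2,6,6-trimethylcyclohex-1-en-1-yl]methanol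
Product: 7 [(1R,4S,6R)-4-(tert-butyldimethylsilyloxy)-2,2,6-trimethyl-7-oxabicyclo[4.1.0]heptan-1-yl]methanol (epoxide oxygen anti to the silyloxy group)
Conditions: Ti(OiPr)4 (1.0 equiv), D-(−)-diethyl tartrate (1.2 equiv), t-BuOOH (anhydrous, 2 equiv), 4 Å molecular sieves, CH2Cl2, −20 °C
Reagents that add atoms: tert-butyl hydroperoxide, CC(C)(C)OO
Why: Katsuki–Sharpless asymmetric epoxidation of the tetrasubstituted primary allylic alcohol; the titanium–D-tartrate complex should deliver the peroxide oxygen to the alkene face anti to the silyloxy group (reagent control), setting both epoxide carbons at once.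

Step 6
Reactants: 7 [(1R,4S,6R)-4-(tert-butyldimethylsilyloxy)-2,2,6-trimethyl-7-oxabicyclo[4.1.0]heptan-1-yl]methanol
Product: 8 (1S,4S,6R)-4-(tert-butyldimethylsilyloxy)-2,2,6-trimethyl-7-oxabicyclo[4.1.0]heptane-1-carbaldehyde
Conditions: Dess–Martin periodinane, NaHCO3, CH2Cl2, 0 °C → rt
Reagents that add atoms: none
Why: Buffered Dess–Martin oxidation of the primary alcohol; the aldehyde has no α-hydrogen, so the epoxide stereocentres cannot epimerise.

Step 7
Reactants: 8 (1S,4S,6R)-4-(tert-butyldimethylsilyloxy)-2,2,6-trimethyl-7-oxabicyclo[4.1.0]heptane-1-carbaldehyde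
Product: 9 2-{(E)-2-[(1S,4S,6R)-4-(tert-butyldimethylsilyloxy)-2,2,6-trimethyl-7-oxabicyclo[4.1.0]heptan-1-yl]ethenyl}-4,4,5,5-tetramethyl-1,3,2-dioxaborolane
Conditions: CrCl2 (8 equiv), Cl2CHBpin (2 equiv), LiI (4 equiv), THF, rt, dark
Reagents that add atoms: 2-(dichloromethyl)-4,4,5,5-tetramethyl-1,3,2-dioxaborolane, ClC(Cl)B1OC(C)(C)C(C)(C)O1
Why: Takai–Utimoto boryl olefination; the geminal dichromium reagent adds to the non-enolisable aldehyde and eliminates to the (E)-alkenylboronate, and the near-neutral divalent chromium reagent should leave the neighbouring epoxide intact.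

Step 8
Reactants: 9 2-{(E)-2-[(1S,4S,6R)-4-(tert-butyldimethylsilyloxy)-2,2,6-trimethyl-7-oxabicyclo[4.1.0]heptan-1-yl]ethenyl}-4,4,5,5-tetramethyl-1,3,2-dioxaborolane
Product: 10 (1R,3S,6S)-1,5,5-trimethyl-6-[(E)-2-(4,4,5,5-tetramethyl-1,3,2-dioxaborolan-2-yl)ethenyl]-7-oxabicyclo[4.1.0]heptan-3-ol
Conditions: Bu4NF (1.5 equiv), THF, 0 °C → rt
Reagents that add atoms: none
Why: Fluoride cleavage of the secondary silyl ether; the pinacol boronate and the epoxide tolerate fluoride, and the hydroxyl is freed here so that no deprotection is needed once ring B is present.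

Step 9
Reactants: 11 propiolic acid
Product: 12 (E)-2,3-dibromoprop-2-enoic acid
Conditions: Br2 (1.0 equiv), CHCl3, 0 °C → rt, dark
Reagents that add atoms: bromine, BrBr
Why: Electrophilic anti-addition of bromine to the alkyne gives the E-dibromide, which places the β-bromine cis to the carboxyl group as needed for lactonisation.

Step 10
Reactants: 12 (E)-2,3-dibromoprop-2-enoic acid; 13 (E)-3-methylpent-2-en-4-yn-1-ol
Product: 15 (5Z)-3-bromo-5-[(2E)-4-hydroxy-2-methylbut-2-en-1-ylidene]furan-2(5H)-one, via bromoenynoic acid 14 (not isolated)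
Conditions: Pd(PPh3)4 (5 mol %), CuI (10 mol %), Et3N (3 equiv), MeCN, rt, dark
Reagents that add atoms: none
Why: Tandem Sonogashira coupling/lactonisation of a (Z)-3-haloacrylic acid: coupling at the more electrophilic β-bromide, then 5-exo-dig anti-addition of the carboxylate across the metal-activated alkyne and protodemetalation, which puts the side chain cis to the ring oxygen and so gives the (Z)-ylidenebutenolide.

Step 11
Reactants: 15 (5Z)-3-bromo-5-[(2E)-4-hydroxy-2-methylbut-2-en-1-ylidene]furan-2(5H)-one; 10 (1R,3S,6S)-1,5,5-trimethyl-6-[(E)-2-(4,4,5,5-tetramethyl-1,3,2-dioxaborolan-2-yl)ethenyl]-7-oxabicyclo[4.1.0]heptan-3-ol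
Product: 16 (5Z)-3-{(E)-2-[(1S,4S,6R)-4-hydroxy-2,2,6-trimethyl-7-oxabicyclo[4.1.0]heptan-1-yl]ethenyl}-5-[(2E)-4-hydroxy-2-methylbut-2-en-1-ylidene]furan-2(5H)-one
Conditions: Pd(PPh3)4 (5 mol %), Ag2O (2 equiv), THF/H2O (10:1), rt → 40 °C, dark
Reagents that add atoms: none
Why: Silver-oxide-promoted Suzuki–Miyaura coupling of the activated α-bromobutenolide with the alkenylboronate, a protocol used for bromofuranones because it avoids strong aqueous base; both alkene geometries are retained.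

Step 12
Reactants: 16 (5Z)-3-{(E)-2-[(1S,4S,6R)-4-hydroxy-2,2,6-trimethyl-7-oxabicyclo[4.1.0]heptan-1-yl]ethenyl}-5-[(2E)-4-hydroxy-2-methylbut-2-en-1-ylidene]furan-2(5H)-one
Product: 17 (2E)-4-[(2Z)-4-{(E)-2-[(1S,4S,6R)-4-hydroxy-2,2,6-trimethyl-7-oxabicyclo[4.1.0]heptan-1-yl]ethenyl}-5-oxofuran-2(5H)-ylidene]-3-methylbut-2-enal
Conditions: MnO2 (activated, 20 equiv), CH2Cl2, rt, dark
Reagents that add atoms: none
Why: Manganese dioxide oxidises only the primary allylic alcohol; the saturated secondary hydroxyl of ring C is not touched.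

Step 13
Reactants: 17 (2E)-4-[(2Z)-4-{(E)-2-[(1S,4S,6R)-4-hydroxy-2,2,6-trimethyl-7-oxabicyclo[4.1.0]heptan-1-yl]ethenyl}-5-oxofuran-2(5H)-ylidene]-3-methylbut-2-enal
Product: 18 (5Z)-3-{(E)-2-[(1S,4S,6R)-4-hydroxy-2,2,6-trimethyl-7-oxabicyclo[4.1.0]heptan-1-yl]ethenyl}-5-[(2E,4E)-5-iodo-2-methylpenta-2,4-dien-1-ylidene]furan-2(5H)-one
Conditions: CrCl2 (8 equiv), CHI3 (2.5 equiv), THF/1,4-dioxane (1:6), 0 °C → rt, dark
Reagents that add atoms: iodoform, IC(I)I
Why: Takai iodo-olefination; the geminal dichromium carbenoid adds chemoselectively to the aldehyde and eliminates to the (E)-alkenyl iodide, and the free hydroxyl is tolerated.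

Step 14
Reactants: 18 (5Z)-3-{(E)-2-[(1S,4S,6R)-4-hydroxy-2,2,6-trimethyl-7-oxabicyclo[4.1.0]heptan-1-yl]ethenyl}-5-[(2E,4E)-5-iodo-2-methylpenta-2,4-dien-1-ylidene]furan-2(5H)-one; 19 (E)-1,2-bis(tributylstannyl)ethene
Product: 20 (5Z)-3-{(E)-2-[(1S,4S,6R)-4-hydroxy-2,2,6-trimethyl-7-oxabicyclo[4.1.0]heptan-1-yl]ethenyl}-5-[(2E,4E,6E)-2-methyl-7-(tributylstannyl)hepta-2,4,6-trien-1-ylidene]furan-2(5H)-one
Conditions: 19 (3 equiv), PdCl2(MeCN)2 (5 mol %), DMF, rt, dark
Reagents that add atoms: none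
Why: Stille mono-coupling of the dienyl iodide with excess distannylethene (a two-carbon linchpin) under ligand-free, base-free conditions; the excess suppresses double coupling and all geometries are retained.

Step 15
Reactants: 4 (R)-4-(tert-butyldimethylsilyloxy)-2,6,6-trimethylcyclohex-1-en-1-yl trifluoromethanesulfonate; 21 1,4-bis(trimethylsilyl)buta-1,3-diyne
Product: 24 tert-butyldimethyl{[(R)-3,5,5-trimethyl-4-[4-(trimethylsilyl)buta-1,3-diyn-1-yl]cyclohex-3-en-1-yl]oxy}silane, via lithium silyldiynide 22 (not isolated), via diynylzinc bromide 23 (not isolated)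
Conditions: 21 (1.5 equiv), MeLi·LiBr, THF, rt; ZnBr2, 0 °C; then 4, Pd(PPh3)4 (5 mol %), THF, rt → 50 °C
Reagents that add atoms: none
Why: Mono-desilylation of the bis-silyl diyne with methyllithium, transmetalation to zinc and Negishi alkynylation of the enol triflate, the standard entry to conjugated diynes from alkenyl electrophiles.

Step 16
Reactants: 24 tert-butyldimethyl{[(R)-3,5,5-trimethyl-4-[4-(trimethylsilyl)buta-1,3-diyn-1-yl]cyclohex-3-en-1-yl]oxy}silane
Product: 25 (R)-4-(buta-1,3-diyn-1-yl)-3,5,5-trimethylcyclohex-3-en-1-ol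
Conditions: Bu4NF (2.5 equiv), THF, 0 °C → rt; product used at once as a solution
Reagents that add atoms: none
Why: Fluoride removes the alkynyl silyl group and the secondary silyl ether in one operation, which saves a separate deprotection.

Step 17
Reactants: 25 (R)-4-(buta-1,3-diyn-1-yl)-3,5,5-trimethylcyclohex-3-en-1-ol
Product: 27 (R)-4-[(E)-4-iodo-3-methylbut-3-en-1-yn-1-yl]-3,5,5-trimethylcyclohex-3-en-1-ol, via alkenylalane 26 (not isolated)
Conditions: Me3Al (4 equiv), Cp2ZrCl2 (0.3 equiv), CH2Cl2, 0 °C → rt; then I2 (1.3 equiv), THF, −30 → 0 °C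
Reagents that add atoms: trimethylaluminium, C[Al](C)C; iodine, II
Why: Negishi zirconium-catalysed methylalumination: syn-addition of methyl–aluminium across the terminal, unhindered alkyne puts methyl on the inner carbon and aluminium on the terminal carbon, and iodinolysis with retention gives the (E)-iodide; the hydroxyl is carried as its aluminium alkoxide and the hindered ring-conjugated alkyne should not react.

Step 18
Reactants: 27 (R)-4-[(E)-4-iodo-3-methylbut-3-en-1-yn-1-yl]-3,5,5-trimethylcyclohex-3-en-1-ol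
Product: 28 (R)-4-[(E)-4-iodo-3-methylbut-3-en-1-yn-1-yl]-3,5,5-trimethylcyclohex-3-en-1-yl acetate
Conditions: Ac2O, pyridine, DMAP (cat.), CH2Cl2, 0 °C → rt
Reagents that add atoms: acetic anhydride, CC(=O)OC(C)=O
Why: Acylation of the secondary alcohol with retention at the carbinol carbon; the alkenyl iodide is inert.

Step 19
Reactants: 28 (R)-4-[(E)-4-iodo-3-methylbut-3-en-1-yn-1-yl]-3,5,5-trimethylcyclohex-3-en-1-yl acetate; 20 (5Z)-3-{(E)-2-[(1S,4S,6R)-4-hydroxy-2,2,6-trimethyl-7-oxabicyclo[4.1.0]heptan-1-yl]ethenyl}-5-[(2E,4E,6E)-2-methyl-7-(tributylstannyl)hepta-2,4,6-trien-1-ylidene]furan-2(5H)-one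
Product: 29 pyrrhoxanthin, (R)-4-{(3E,5E,7E,9E)-11-[(2Z)-4-{(E)-2-[(1S,4S,6R)-4-hydroxy-2,2,6-trimethyl-7-oxabicyclo[4.1.0]heptan-1-yl]ethenyl}-5-oxofuran-2(5H)-ylidene]-3,10-dimethylundeca-3,5,7,9-tetraen-1-yn-1-yl}-3,5,5-trimethylcyclohex-3-en-1-yl acetate
Conditions: 20 (1.1 equiv), Pd2(dba)3 (5 mol %), AsPh3 (40 mol %), NMP, rt, dark, argon
Reagents that add atoms: none
Why: Stille coupling: zerovalent palladium inserts into the C(sp2)–I bond of 28, the trienyl group of 20 passes from tin to palladium (AsPh3 keeps this step fast at room temperature), and reductive elimination forms the C10′–C11′ bond; the closest known reaction type is the alkenyl iodide/alkenylstannane coupling used to close carotenoid and retinoid polyene chains. No ring is closed and no stereocentre is formed; the four existing stereocentres (one in ring A, three in ring C) are remote and untouched. The E geometry at the C(CH3)=CH alkene (from the syn-methylalumination) and at the terminal alkene of the triene (from the distannylethene) is carried through, because oxidative addition, transmetalation and reductive elimination are each stereoretentive. The selectivity needed is chemoselectivity for the C–I bond over the allylic epoxide of ring C, the enol lactone of ring B and the acetate of ring A; the base-free, fluoride-free conditions at room temperature and the fast insertion into the unhindered alkenyl iodide should secure it. Light is excluded so that the (Z)-ylidene bond and the polyene do not isomerise.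

Compound list
1 | (4R,6R)-4-hydroxy-2,2,6-trimethylcyclohexanone (actinol) | O[C@@H]1C[C@@H](C)C(=O)C(C)(C)C1 | starting material
2 | (4R,6R)-4-(tert-butyldimethylsilyloxy)-2,2,6-trimethylcyclohexanone | CC(C)(C)[Si](C)(C)O[C@@H]1C[C@@H](C)C(=O)C(C)(C)C1 | intermediate
3 | lithium (R)-4-(tert-butyldimethylsilyloxy)-2,6,6-trimethylcyclohex-1-en-1-olate | CC(C)(C)[Si](C)(C)O[C@@H]1CC(C)=C([O-])C(C)(C)C1.[Li+] | intermediate
4 | (R)-4-(tert-butyldimethylsilyloxy)-2,6,6-trimethylcyclohex-1-en-1-yl trifluoromethanesulfonate | CC(C)(C)[Si](C)(C)O[C@@H]1CC(C)=C(OS(=O)(=O)C(F)(F)F)C(C)(C)C1 | intermediate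
5 | methyl (R)-4-(tert-butyldimethylsilyloxy)-2,6,6-trimethylcyclohex-1-ene-1-carboxylate | CC(C)(C)[Si](C)(C)O[C@@H]1CC(C)=C(C(=O)OC)C(C)(C)C1 | intermediate
6 | [(R)-4-(tert-butyldimethylsilyloxy)-2,6,6-trimethylcyclohex-1-en-1-yl]methanol | CC(C)(C)[Si](C)(C)O[C@@H]1CC(C)=C(CO)C(C)(C)C1 | intermediate
7 | [(1R,4S,6R)-4-(tert-butyldimethylsilyloxy)-2,2,6-trimethyl-7-oxabicyclo[4.1.0]heptan-1-yl]methanol | OC[C@@]12O[C@]1(C)C[C@@H](O[Si](C)(C)C(C)(C)C)CC2(C)C | intermediate
8 | (1S,4S,6R)-4-(tert-butyldimethylsilyloxy)-2,2,6-trimethyl-7-oxabicyclo[4.1.0]heptane-1-carbaldehyde | O=C[C@@]12O[C@]1(C)C[C@@H](O[Si](C)(C)C(C)(C)C)CC2(C)C | intermediate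
9 | 2-{(E)-2-[(1S,4S,6R)-4-(tert-butyldimethylsilyloxy)-2,2,6-trimethyl-7-oxabicyclo[4.1.0]heptan-1-yl]ethenyl}-4,4,5,5-tetramethyl-1,3,2-dioxaborolane | CC1(C)OB(/C=C/[C@@]23O[C@]2(C)C[C@@H](O[Si](C)(C)C(C)(C)C)CC3(C)C)OC1(C)C | intermediate
10 | (1R,3S,6S)-1,5,5-trimethyl-6-[(E)-2-(4,4,5,5-tetramethyl-1,3,2-dioxaborolan-2-yl)ethenyl]-7-oxabicyclo[4.1.0]heptan-3-ol | CC1(C)OB(/C=C/[C@@]23O[C@]2(C)C[C@@H](O)CC3(C)C)OC1(C)C | intermediate
11 | propiolic acid | C#CC(=O)O | starting material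
12 | (E)-2,3-dibromoprop-2-enoic acid | OC(=O)/C(Br)=C\Br | intermediate
13 | (E)-3-methylpent-2-en-4-yn-1-ol | C#C/C(C)=C/CO | starting material
14 | (2E,6E)-2-bromo-8-hydroxy-6-methylocta-2,6-dien-4-ynoic acid | OC(=O)/C(Br)=C\C#C/C(C)=C/CO | intermediate
15 | (5Z)-3-bromo-5-[(2E)-4-hydroxy-2-methylbut-2-en-1-ylidene]furan-2(5H)-one | OC/C=C(C)/C=C1C=C(Br)C(=O)O/1 | intermediate
16 | (5Z)-3-{(E)-2-[(1S,4S,6R)-4-hydroxy-2,2,6-trimethyl-7-oxabicyclo[4.1.0]heptan-1-yl]ethenyl}-5-[(2E)-4-hydroxy-2-methylbut-2-en-1-ylidene]furan-2(5H)-one | OC/C=C(C)/C=C1C=C(/C=C/[C@@]23O[C@]2(C)C[C@@H](O)CC3(C)C)C(=O)O/1 | intermediate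
17 | (2E)-4-[(2Z)-4-{(E)-2-[(1S,4S,6R)-4-hydroxy-2,2,6-trimethyl-7-oxabicyclo[4.1.0]heptan-1-yl]ethenyl}-5-oxofuran-2(5H)-ylidene]-3-methylbut-2-enal | O=C/C=C(C)/C=C1C=C(/C=C/[C@@]23O[C@]2(C)C[C@@H](O)CC3(C)C)C(=O)O/1 | intermediate
18 | (5Z)-3-{(E)-2-[(1S,4S,6R)-4-hydroxy-2,2,6-trimethyl-7-oxabicyclo[4.1.0]heptan-1-yl]ethenyl}-5-[(2E,4E)-5-iodo-2-methylpenta-2,4-dien-1-ylidene]furan-2(5H)-one | I/C=C/C=C(C)/C=C1C=C(/C=C/[C@@]23O[C@]2(C)C[C@@H](O)CC3(C)C)C(=O)O/1 | intermediate
19 | (E)-1,2-bis(tributylstannyl)ethene | CCCC[Sn](CCCC)(CCCC)/C=C/[Sn](CCCC)(CCCC)CCCC | starting material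
20 | (5Z)-3-{(E)-2-[(1S,4S,6R)-4-hydroxy-2,2,6-trimethyl-7-oxabicyclo[4.1.0]heptan-1-yl]ethenyl}-5-[(2E,4E,6E)-2-methyl-7-(tributylstannyl)hepta-2,4,6-trien-1-ylidene]furan-2(5H)-one | CCCC[Sn](CCCC)(CCCC)/C=C/C=C/C=C(C)/C=C1C=C(/C=C/[C@@]23O[C@]2(C)C[C@@H](O)CC3(C)C)C(=O)O/1 | intermediate
21 | 1,4-bis(trimethylsilyl)buta-1,3-diyne | C[Si](C)(C)C#CC#C[Si](C)(C)C | starting material
22 | lithium 4-(trimethylsilyl)buta-1,3-diyn-1-ide | [Li+].[C-]#CC#C[Si](C)(C)C | intermediate
23 | bromo[4-(trimethylsilyl)buta-1,3-diyn-1-yl]zinc | Br[Zn]C#CC#C[Si](C)(C)C | intermediate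
24 | tert-butyldimethyl{[(R)-3,5,5-trimethyl-4-[4-(trimethylsilyl)buta-1,3-diyn-1-yl]cyclohex-3-en-1-yl]oxy}silane | CC(C)(C)[Si](C)(C)O[C@@H]1CC(C)=C(C#CC#C[Si](C)(C)C)C(C)(C)C1 | intermediate
25 | (R)-4-(buta-1,3-diyn-1-yl)-3,5,5-trimethylcyclohex-3-en-1-ol | O[C@@H]1CC(C)=C(C#CC#C)C(C)(C)C1 | intermediate
26 | dimethylaluminium alkoxide of (R)-4-[(E)-4-(dimethylalumanyl)-3-methylbut-3-en-1-yn-1-yl]-3,5,5-trimethylcyclohex-3-en-1-ol | C[Al](C)O[C@@H]1CC(C)=C(C#C/C(C)=C/[Al](C)C)C(C)(C)C1 | intermediate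
27 | (R)-4-[(E)-4-iodo-3-methylbut-3-en-1-yn-1-yl]-3,5,5-trimethylcyclohex-3-en-1-ol | O[C@@H]1CC(C)=C(C#C/C(C)=C/I)C(C)(C)C1 | intermediate
28 | (R)-4-[(E)-4-iodo-3-methylbut-3-en-1-yn-1-yl]-3,5,5-trimethylcyclohex-3-en-1-yl acetate | CC(=O)O[C@@H]1CC(C)=C(C#C/C(C)=C/I)C(C)(C)C1 | intermediate
29 | pyrrhoxanthin | CC(=O)O[C@@H]1CC(C)=C(C#C/C(C)=C/C=C/C=C/C=C(C)/C=C2C=C(/C=C/[C@@]34O[C@]3(C)C[C@@H](O)CC4(C)C)C(=O)O/2)C(C)(C)C1 | target

Total step count: 19.
Longest linear sequence: 13 steps (steps 1–8, 11–14 and 19).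

Steps most likely to fail

Step 17. The methyl–aluminium addition may go to the wrong carbon of the terminal alkyne or onto the ring-conjugated alkyne, and the terminal diyne may oligomerise under the Lewis-acidic conditions. The fallback sets out from ketone 2 and comes back at 27. The iodoalkene is made on the simplest substrate and joined to ring A by carbonyl addition. Propargyl alcohol is methylaluminated and iodinated (Me3Al, Cp2ZrCl2; I2) to (E)-3-iodo-2-methylprop-2-en-1-ol F1, oxidised with MnO2 to (E)-3-iodo-2-methylprop-2-enal F2, and homologated with lithiated trimethylsilyldiazomethane (Colvin rearrangement) to (E)-4-iodo-3-methylbut-3-en-1-yne F3. Its lithium acetylide (LiN(SiMe3)2, CeCl3, THF, −78 °C) should add to ketone 2 to give the tertiary propargylic alcohol F4. Dehydration with POCl3/pyridine, for which only one β-hydrogen is available, should give the silyl-protected iodoenyne F5, and Bu4NF then gives 27.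

Step 11. The oxygen base may open the enol lactone of 15, or the boronate may be protodeborylated before transmetalation. The fallback sets out from aldehyde 8 and comes back at 16, making the same bond by a base-free Stille coupling. Dibromomethane is lithiated (LiN(iPr)2, −90 °C) and stannylated with Bu3SnCl to (dibromomethyl)tributylstannane F6. With CrCl2/LiI this converts 8 into the silyl-protected (E)-alkenylstannane F7 (Hodgson olefination). Bu4NF gives the hydroxy alkenylstannane F8, which is coupled with bromide 15 (Pd2(dba)3, AsPh3, NMP, rt) to give 16.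

Step 13. The chromium iodo-olefination of the conjugated enal may give poor E-selectivity, and the Lewis-acidic trivalent chromium formed may open the allylic epoxide. The fallback sets out from 17 and comes back at 20, bringing in the three chain carbons and the tin together by a Horner–Wadsworth–Emmons reaction. Propargyl alcohol is hydrostannylated (Bu3SnH, AIBN) to (E)-3-(tributylstannyl)prop-2-en-1-ol F9, converted with CBr4/PPh3 into (E)-(3-bromoprop-1-en-1-yl)tributylstannane F10, and by Arbuzov reaction with P(OEt)3 into diethyl [(E)-3-(tributylstannyl)prop-2-en-1-yl]phosphonate F11. Its lithium anion (LiN(SiMe3)2, THF, −78 °C) should olefinate 17 to give 20 directly, bypassing 18.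

Further compounds
F1 | step 17 | (E)-3-iodo-2-methylprop-2-en-1-ol | OC/C(C)=C/I
F2 | step 17 | (E)-3-iodo-2-methylprop-2-enal | O=C/C(C)=C/I
F3 | step 17 | (E)-4-iodo-3-methylbut-3-en-1-yne | C#C/C(C)=C/I
F4 | step 17 | (4R,6R)-4-(tert-butyldimethylsilyloxy)-1-[(E)-4-iodo-3-methylbut-3-en-1-yn-1-yl]-2,2,6-trimethylcyclohexan-1-ol (carbinol epimers) | CC(C)(C)[Si](C)(C)O[C@@H]1C[C@@H](C)C(O)(C#C/C(C)=C/I)C(C)(C)C1
F5 | step 17 | tert-butyl{[(R)-4-[(E)-4-iodo-3-methylbut-3-en-1-yn-1-yl]-3,5,5-trimethylcyclohex-3-en-1-yl]oxy}dimethylsilane | CC(C)(C)[Si](C)(C)O[C@@H]1CC(C)=C(C#C/C(C)=C/I)C(C)(C)C1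
F6 | step 11 | (dibromomethyl)tributylstannane | BrC(Br)[Sn](CCCC)(CCCC)CCCC
F7 | step 11 | tert-butyldimethyl{[(1R,3S,6S)-1,5,5-trimethyl-6-[(E)-2-(tributylstannyl)ethenyl]-7-oxabicyclo[4.1.0]heptan-3-yl]oxy}silane (ring configuration as in 9) | CCCC[Sn](CCCC)(CCCC)/C=C/[C@@]12O[C@]1(C)C[C@@H](O[Si](C)(C)C(C)(C)C)CC2(C)C
F8 | step 11 | (1R,3S,6S)-1,5,5-trimethyl-6-[(E)-2-(tributylstannyl)ethenyl]-7-oxabicyclo[4.1.0]heptan-3-ol | CCCC[Sn](CCCC)(CCCC)/C=C/[C@@]12O[C@]1(C)C[C@@H](O)CC2(C)C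
F9 | step 13 | (E)-3-(tributylstannyl)prop-2-en-1-ol | OC/C=C/[Sn](CCCC)(CCCC)CCCC
F10 | step 13 | (E)-(3-bromoprop-1-en-1-yl)tributylstannane | BrC/C=C/[Sn](CCCC)(CCCC)CCCC
F11 | step 13 | diethyl [(E)-3-(tributylstannyl)prop-2-en-1-yl]phosphonate | CCOP(=O)(C/C=C/[Sn](CCCC)(CCCC)CCCC)OCC
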